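**Retrosynthetic overview**
1. The C(sp3)–C(sp2) bond next to the trisubstituted E-alkene is cut (late Negishi coupling), giving vinyl iodide 17 (14 C) and chromene iodide 36 (12 C + 2 O of the target).
2. 17 comes from Zr-catalysed carboalumination/iodination of alkyne 14, made from iodide 12 and acetylide; the ring stereocentre comes from a Johnson–Claisen 1,3-chirality transfer on (R)-allylic alcohol 6 (CBS reduction of enone 5).
3. 36 comes from chromene 34, whose pyran ring is closed by Pd-catalysed aryl C–O coupling of Z-alkenyl tertiary carbinol 33 (Lindlar, Sonogashira of 31 with 28).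
4. The tertiary carbinol 28 comes from Sharpless epoxidation of 23 and epoxy chloride-to-alkynol fragmentation; its C–O bond is never broken afterwards.
5. Ring order: cyclohexene (Robinson annulation, step 1), benzene ring bought as 3-iodophenol, pyran ring (step 17).

Assumption: MeC(OMe)3, LiC≡CH·ethylenediamine, Me3Al and (CH2O)n are treated as small carbon building blocks and numbered as starting materials; TBS and TIPS are protecting groups.

**Step 1**
Reactants: 1 isobutyraldehyde + 2 pent-1-en-3-one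
Product: 5 2,4,4-trimethylcyclohex-2-en-1-one, via 2,2-dimethyl-5-oxoheptanal 3 (not isolated), via aldol 3-hydroxy-2,4,4-trimethylcyclohexan-1-one 4 (not isolated)
Conditions: cat. H2SO4, PhMe, 50 °C then reflux (Dean–Stark)
Reagents that add atoms: none
Why: Acid-catalysed Michael addition of the aldehyde enol to the enone followed by intramolecular aldol condensation (Robinson annulation) closes the cyclohexenone; no stereocentre is formed.

**Step 2**
Reactants: 5 2,4,4-trimethylcyclohex-2-en-1-one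
Product: 6 (1R)-2,4,4-trimethylcyclohex-2-en-1-ol
Conditions: (S)-Me-CBS (10 mol%), BH3·SMe2, THF, −20 °C; MeOH, aq. work-up
Reagents that add atoms: none
Why: Corey–Bakshi–Shibata reduction in which the α-methyl alkenyl arm acts as the large group on the (S)-oxazaborolidine·BH3 complex, so hydride delivery gives the (R)-carbinol.

**Step 3**
Reactants: 6 (1R)-2,4,4-trimethylcyclohex-2-en-1-ol + 7 trimethyl orthoacetate
Product: 10 methyl 2-[(1S)-2,6,6-trimethylcyclohex-2-en-1-yl]acetate, via mixed orthoester 8 (not isolated), via ketene acetal 9 (not isolated)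
Conditions: MeC(OMe)3 (6 equiv), EtCO2H (cat.), o-xylene, 140 °C (sealed tube), 24–48 h
Reagents that add atoms: none
Why: Johnson–Claisen rearrangement: the suprafacial [3,3] shift puts CH2CO2Me on C3 on the ring face that carried the C1–O bond, so (R)-6 gives the (S) ring stereocentre and moves the double bond to C(Me)=CH.

**Step 4**
Reactants: 10 methyl 2-[(1S)-2,6,6-trimethylcyclohex-2-en-1-yl]acetate
Product: 11 2-[(1S)-2,6,6-trimethylcyclohex-2-en-1-yl]ethan-1-ol
Conditions: LiAlH4, Et2O, 0 °C; Fieser work-up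
Reagents that add atoms: none
Why: Hydride reduction of the ester to the primary alcohol; the stereocentre is β to the carbonyl and cannot epimerise.

**Step 5**
Reactants: 11 2-[(1S)-2,6,6-trimethylcyclohex-2-en-1-yl]ethan-1-ol
Product: 12 (6S)-6-(2-iodoethyl)-1,5,5-trimethylcyclohex-1-ene
Conditions: I2, PPh3, imidazole, CH2Cl2, 0 °C → rt
Reagents that add atoms: iodine, II
Why: Appel-type iodination of an unhindered primary alcohol; the stereocentre is untouched.

**Step 6**
Reactants: 12 (6S)-6-(2-iodoethyl)-1,5,5-trimethylcyclohex-1-ene + 13 lithium acetylide–ethylenediamine complex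
Product: 14 (6S)-6-(but-3-yn-1-yl)-1,5,5-trimethylcyclohex-1-ene
Conditions: DMSO, 10 °C → rt
Reagents that add atoms: none
Why: SN2 alkylation of acetylide by a primary iodide in a dipolar aprotic solvent gives the terminal alkyne directly.

**Step 7**
Reactants: 14 (6S)-6-(but-3-yn-1-yl)-1,5,5-trimethylcyclohex-1-ene + 15 trimethylaluminium
Product: 17 (6S)-6-[(3E)-4-iodo-3-methylbut-3-en-1-yl]-1,5,5-trimethylcyclohex-1-ene, via alkenyldimethylalane 16 (not isolated)
Conditions: Me3Al (2.5 equiv), Cp2ZrCl2 (0.25 equiv), CH2Cl2, 0 °C → rt; then I2, THF, −30 → 0 °C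
Reagents that add atoms: iodine, II
Why: Negishi Zr-catalysed carboalumination adds Me–Al syn across the terminal alkyne (Me on the internal carbon) and iodinolysis with retention gives the (E)-vinyl iodide; the trisubstituted ring alkene is inert.

**Step 8**
Reactants: 18 but-3-yn-1-ol
Product: 19 (but-3-yn-1-yloxy)(tert-butyl)dimethylsilane
Conditions: TBSCl, imidazole, CH2Cl2, rt
Reagents that add atoms: tert-butyldimethylsilyl chloride, CC(C)(C)[Si](C)(C)Cl
Why: Standard silylation protects the primary alcohol for the organometallic steps that follow.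

**Step 9**
Reactants: 19 (but-3-yn-1-yloxy)(tert-butyl)dimethylsilane + 15 trimethylaluminium + 20 formaldehyde (as paraformaldehyde)
Product: 23 (2E)-5-[(tert-butyldimethylsilyl)oxy]-3-methylpent-2-en-1-ol, via alkenyldimethylalane 21 (not isolated), via lithium butylalanate 22 (not isolated)
Conditions: Me3Al, Cp2ZrCl2 (0.25 equiv), CH2Cl2, rt; then n-BuLi, THF, −78 → 0 °C; (CH2O)n, rt
Reagents that add atoms: none
Why: Negishi carboalumination (syn Me–Al addition), activation as the alanate and hydroxymethylation with retention give the geraniol-type (E)-allylic alcohol as a single isomer.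

**Step 10**
Reactants: 23 (2E)-5-[(tert-butyldimethylsilyl)oxy]-3-methylpent-2-en-1-ol
Product: 24 [(2S,3S)-3-{2-[(tert-butyldimethylsilyl)oxy]ethyl}-3-methyloxiran-2-yl]methanol
Conditions: Ti(OiPr)4 (10 mol%), L-(+)-DET (12 mol%), t-BuOOH, 4 Å MS, CH2Cl2, −20 °C
Reagents that add atoms: tert-butyl hydroperoxide, CC(C)(C)OO
Why: Sharpless asymmetric epoxidation; the L-(+)-tartrate catalyst epoxidises the same face as in geraniol and gives the (2S,3S)-epoxy alcohol, setting the future chromene C2 as (S).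

**Step 11**
Reactants: 24 [(2S,3S)-3-{2-[(tert-butyldimethylsilyl)oxy]ethyl}-3-methyloxiran-2-yl]methanol
Product: 25 tert-butyl{2-[(2S,3R)-3-(chloromethyl)-2-methyloxiran-2-yl]ethoxy}dimethylsilane
Conditions: PPh3, CCl4, NaHCO3, reflux
Reagents that add atoms: carbon tetrachloride, ClC(Cl)(Cl)Cl
Why: Appel chlorination of the primary alcohol under buffered conditions leaves the epoxide intact (only the CIP descriptor of the CH carbon changes).

**Step 12**
Reactants: 25 tert-butyl{2-[(2S,3R)-3-(chloromethyl)-2-methyloxiran-2-yl]ethoxy}dimethylsilane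
Product: 28 (3S)-5-[(tert-butyldimethylsilyl)oxy]-3-methylpent-1-yn-3-ol, via lithium chlorovinyl alkoxide 26 (not isolated), via dilithio alkynyl alkoxide 27 (not isolated)
Conditions: n-BuLi (3.2 equiv), THF, −78 → −30 °C; aq. NH4Cl
Reagents that add atoms: none
Why: Base-induced fragmentation of the 2,3-epoxy chloride (α-lithiation, epoxide opening, E2 to the alkyne) gives the tertiary propargylic alcohol; the C–O bond of the quaternary carbon is never broken, so its configuration is retained.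

**Step 13**
Reactants: 29 3-iodophenol
Product: 30 4-bromo-3-iodophenol
Conditions: NBS, MeCN, −10 °C → rt
Reagents that add atoms: N-bromosuccinimide, O=C1CCC(=O)N1Br
Why: Electrophilic aromatic bromination goes para to the strongly directing OH, placing Br where the pyran oxygen will later be attached.

**Step 14**
Reactants: 30 4-bromo-3-iodophenol
Product: 31 (4-bromo-3-iodophenoxy)triisopropylsilane
Conditions: TIPSCl, imidazole, DMF, rt
Reagents that add atoms: triisopropylsilyl chloride, CC(C)[Si](Cl)(C(C)C)C(C)C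
Why: Silylation gives a base-robust aryl TIPS ether that survives the Pd steps and is removed by fluoride at the end.

**Step 15**
Reactants: 28 (3S)-5-[(tert-butyldimethylsilyl)oxy]-3-methylpent-1-yn-3-ol + 31 (4-bromo-3-iodophenoxy)triisopropylsilane
Product: 32 (3S)-1-{2-bromo-5-[(triisopropylsilyl)oxy]phenyl}-5-[(tert-butyldimethylsilyl)oxy]-3-methylpent-1-yn-3-ol
Conditions: PdCl2(PPh3)2 (2 mol%), CuI (4 mol%), Et3N, THF, rt
Reagents that add atoms: none
Why: Sonogashira coupling at room temperature is selective for the C–I bond over the ortho C–Br bond.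

**Step 16**
Reactants: 32 (3S)-1-{2-bromo-5-[(triisopropylsilyl)oxy]phenyl}-5-[(tert-butyldimethylsilyl)oxy]-3-methylpent-1-yn-3-ol
Product: 33 (1Z,3S)-1-{2-bromo-5-[(triisopropylsilyl)oxy]phenyl}-5-[(tert-butyldimethylsilyl)oxy]-3-methylpent-1-en-3-ol
Conditions: H2 (1 atm), Lindlar catalyst, quinoline, EtOAc, rt
Reagents that add atoms: none
Why: Lindlar semihydrogenation adds H2 syn to give the Z-alkene needed for ring closure, without touching the aryl bromide.

**Step 17**
Reactants: 33 (1Z,3S)-1-{2-bromo-5-[(triisopropylsilyl)oxy]phenyl}-5-[(tert-butyldimethylsilyl)oxy]-3-methylpent-1-en-3-ol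
Product: 34 tert-butyldimethyl{2-[(2S)-2-methyl-6-(triisopropylsilyloxy)-2H-chromen-2-yl]ethoxy}silane
Conditions: Pd(OAc)2 (3 mol%), 2-(di-tert-butylphosphino)-1,1'-binaphthyl (4 mol%), Cs2CO3, PhMe, 80 °C
Reagents that add atoms: none
Why: Buchwald-type intramolecular Pd-catalysed C–O coupling: the tertiary alkoxide has no β-hydrogen and the Z-alkene pre-organises the six-membered ring; the stereocentre is retained because its C–O bond is not broken.

**Step 18**
Reactants: 34 tert-butyldimethyl{2-[(2S)-2-methyl-6-(triisopropylsilyloxy)-2H-chromen-2-yl]ethoxy}silane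
Product: 35 2-[(2S)-2-methyl-6-(triisopropylsilyloxy)-2H-chromen-2-yl]ethan-1-ol
Conditions: PPTS (0.2 equiv), MeOH, rt
Reagents that add atoms: none
Why: Mild acid methanolysis cleaves the primary alkyl TBS ether; the aryl TIPS ether and the chromene are stable.

**Step 19**
Reactants: 35 2-[(2S)-2-methyl-6-(triisopropylsilyloxy)-2H-chromen-2-yl]ethan-1-ol
Product: 36 {[(2S)-2-(2-iodoethyl)-2-methyl-2H-chromen-6-yl]oxy}triisopropylsilane
Conditions: I2, PPh3, imidazole, CH2Cl2, 0 °C
Reagents that add atoms: iodine, II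
Why: Appel-type iodination of the primary alcohol under neutral conditions; the quaternary stereocentre is not involved.

**Step 20**
Reactants: 36 {[(2S)-2-(2-iodoethyl)-2-methyl-2H-chromen-6-yl]oxy}triisopropylsilane + 17 (6S)-6-[(3E)-4-iodo-3-methylbut-3-en-1-yl]-1,5,5-trimethylcyclohex-1-ene
Product: 38 triisopropyl({(2S)-2-methyl-2-{(3E)-4-methyl-6-[(1S)-2,6,6-trimethylcyclohex-2-en-1-yl]hex-3-en-1-yl}-2H-chromen-6-yl}oxy)silane, via alkylzinc iodide 37 (not isolated)
Conditions: Zn dust (activated with TMSCl/BrCH2CH2Br), LiCl, THF, 40 °C; then 17, PdCl2(dppf) (5 mol%), THF, rt → 45 °C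
Reagents that add atoms: none
Why: Zinc insertion into the primary iodide and Negishi C(sp3)–C(sp2) cross-coupling join the two halves with retention of the E-olefin geometry; both stereocentres are remote from the reacting carbons.

**Step 21**
Reactants: 38 triisopropyl({(2S)-2-methyl-2-{(3E)-4-methyl-6-[(1S)-2,6,6-trimethylcyclohex-2-en-1-yl]hex-3-en-1-yl}-2H-chromen-6-yl}oxy)silane
Product: 39 (2S)-2-methyl-2-{(3E)-4-methyl-6-[(1S)-2,6,6-trimethylcyclohex-2-en-1-yl]hex-3-en-1-yl}-2H-chromen-6-ol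
Conditions: TBAF, THF, 0 °C; aq. NH4Cl
Reagents that add atoms: none
Why: Fluoride-mediated desilylation of the aryl silyl ether frees the phenol without acid, so the chromene and the alkenes are unaffected.

**Compound list**
1 | isobutyraldehyde (2-methylpropanal) | CC(C)C=O | starting material
2 | pent-1-en-3-one (ethyl vinyl ketone) | CCC(=O)C=C | starting material
3 | 2,2-dimethyl-5-oxoheptanal | CCC(=O)CCC(C)(C)C=O | intermediate (not isolated)
4 | 3-hydroxy-2,4,4-trimethylcyclohexan-1-one (diastereomer mixture) | CC1C(O)C(C)(C)CCC1=O | intermediate (not isolated)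
5 | 2,4,4-trimethylcyclohex-2-en-1-one | CC1=CC(C)(C)CCC1=O | intermediate
6 | (1R)-2,4,4-trimethylcyclohex-2-en-1-ol | O[C@H]1C(C)=CC(C)(C)CC1 | intermediate
7 | trimethyl orthoacetate | CC(OC)(OC)OC | starting material
8 | (1R)-2,4,4-trimethylcyclohex-2-en-1-yl dimethyl orthoacetate (mixed orthoester) | CC(OC)(OC)O[C@H]1C(C)=CC(C)(C)CC1 | intermediate (not isolated)
9 | 1-methoxyvinyl (1R)-2,4,4-trimethylcyclohex-2-en-1-yl ether (ketene acetal) | C=C(OC)O[C@H]1C(C)=CC(C)(C)CC1 | intermediate (not isolated)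
10 | methyl 2-[(1S)-2,6,6-trimethylcyclohex-2-en-1-yl]acetate | CC1=CCCC(C)(C)[C@@H]1CC(=O)OC | intermediate
11 | 2-[(1S)-2,6,6-trimethylcyclohex-2-en-1-yl]ethan-1-ol | CC1=CCCC(C)(C)[C@@H]1CCO | intermediate
12 | (6S)-6-(2-iodoethyl)-1,5,5-trimethylcyclohex-1-ene | CC1=CCCC(C)(C)[C@@H]1CCI | intermediate
13 | lithium acetylide–ethylenediamine complex | [Li+].[C-]#C.NCCN | starting material
14 | (6S)-6-(but-3-yn-1-yl)-1,5,5-trimethylcyclohex-1-ene | CC1=CCCC(C)(C)[C@@H]1CCC#C | intermediate
15 | trimethylaluminium | C[Al](C)C | starting material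
16 | dimethyl{(1E)-2-methyl-4-[(1S)-2,6,6-trimethylcyclohex-2-en-1-yl]but-1-en-1-yl}alane | CC1=CCCC(C)(C)[C@@H]1CC/C(C)=C/[Al](C)C | intermediate (not isolated)
17 | (6S)-6-[(3E)-4-iodo-3-methylbut-3-en-1-yl]-1,5,5-trimethylcyclohex-1-ene | CC1=CCCC(C)(C)[C@@H]1CC/C(C)=C/I | intermediate
18 | but-3-yn-1-ol | C#CCCO | starting material
19 | (but-3-yn-1-yloxy)(tert-butyl)dimethylsilane | C#CCCO[Si](C)(C)C(C)(C)C | intermediate
20 | formaldehyde (used as paraformaldehyde) | C=O | starting material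
21 | {(1E)-4-[(tert-butyldimethylsilyl)oxy]-2-methylbut-1-en-1-yl}dimethylalane | C/C(CCO[Si](C)(C)C(C)(C)C)=C\[Al](C)C | intermediate (not isolated)
22 | lithium butyl{(1E)-4-[(tert-butyldimethylsilyl)oxy]-2-methylbut-1-en-1-yl}dimethylalanate | [Li+].CCCC[Al-](C)(C)/C=C(\C)CCO[Si](C)(C)C(C)(C)C | intermediate (not isolated)
23 | (2E)-5-[(tert-butyldimethylsilyl)oxy]-3-methylpent-2-en-1-ol | C/C(CCO[Si](C)(C)C(C)(C)C)=C\CO | intermediate
24 | [(2S,3S)-3-{2-[(tert-butyldimethylsilyl)oxy]ethyl}-3-methyloxiran-2-yl]methanol | OC[C@@H]1O[C@@]1(C)CCO[Si](C)(C)C(C)(C)C | intermediate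
25 | tert-butyl{2-[(2S,3R)-3-(chloromethyl)-2-methyloxiran-2-yl]ethoxy}dimethylsilane | ClC[C@@H]1O[C@@]1(C)CCO[Si](C)(C)C(C)(C)C | intermediate
26 | lithium (3S)-5-[(tert-butyldimethylsilyl)oxy]-1-chloro-3-methylpent-1-en-3-olate | [Li+].[O-][C@](C)(C=CCl)CCO[Si](C)(C)C(C)(C)C | intermediate (not isolated)
27 | dilithium salt of (3S)-5-[(tert-butyldimethylsilyl)oxy]-3-methylpent-1-yn-3-ol (acetylide alkoxide) | [Li+].[Li+].[C-]#C[C@@](C)([O-])CCO[Si](C)(C)C(C)(C)C | intermediate (not isolated)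
28 | (3S)-5-[(tert-butyldimethylsilyl)oxy]-3-methylpent-1-yn-3-ol | C#C[C@@](C)(O)CCO[Si](C)(C)C(C)(C)C | intermediate
29 | 3-iodophenol | Oc1cccc(I)c1 | starting material
30 | 4-bromo-3-iodophenol | Oc1ccc(Br)c(I)c1 | intermediate
31 | (4-bromo-3-iodophenoxy)triisopropylsilane | CC(C)[Si](Oc1ccc(Br)c(I)c1)(C(C)C)C(C)C | intermediate
32 | (3S)-1-{2-bromo-5-[(triisopropylsilyl)oxy]phenyl}-5-[(tert-butyldimethylsilyl)oxy]-3-methylpent-1-yn-3-ol | Brc1ccc(O[Si](C(C)C)(C(C)C)C(C)C)cc1C#C[C@@](C)(O)CCO[Si](C)(C)C(C)(C)C | intermediate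
33 | (1Z,3S)-1-{2-bromo-5-[(triisopropylsilyl)oxy]phenyl}-5-[(tert-butyldimethylsilyl)oxy]-3-methylpent-1-en-3-ol | Brc1ccc(O[Si](C(C)C)(C(C)C)C(C)C)cc1/C=C\[C@@](C)(O)CCO[Si](C)(C)C(C)(C)C | intermediate
34 | tert-butyldimethyl{2-[(2S)-2-methyl-6-(triisopropylsilyloxy)-2H-chromen-2-yl]ethoxy}silane | CC(C)(C)[Si](C)(C)OCC[C@@]1(C)C=Cc2cc(O[Si](C(C)C)(C(C)C)C(C)C)ccc2O1 | intermediate
35 | 2-[(2S)-2-methyl-6-(triisopropylsilyloxy)-2H-chromen-2-yl]ethan-1-ol | OCC[C@@]1(C)C=Cc2cc(O[Si](C(C)C)(C(C)C)C(C)C)ccc2O1 | intermediate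
36 | {[(2S)-2-(2-iodoethyl)-2-methyl-2H-chromen-6-yl]oxy}triisopropylsilane | ICC[C@@]1(C)C=Cc2cc(O[Si](C(C)C)(C(C)C)C(C)C)ccc2O1 | intermediate
37 | iodo{2-[(2S)-2-methyl-6-(triisopropylsilyloxy)-2H-chromen-2-yl]ethyl}zinc | I[Zn]CC[C@@]1(C)C=Cc2cc(O[Si](C(C)C)(C(C)C)C(C)C)ccc2O1 | intermediate (not isolated)
38 | triisopropyl({(2S)-2-methyl-2-{(3E)-4-methyl-6-[(1S)-2,6,6-trimethylcyclohex-2-en-1-yl]hex-3-en-1-yl}-2H-chromen-6-yl}oxy)silane | CC1=CCCC(C)(C)[C@@H]1CC/C(C)=C/CC[C@@]1(C)C=Cc2cc(O[Si](C(C)C)(C(C)C)C(C)C)ccc2O1 | intermediate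
39 | (2S)-2-methyl-2-{(3E)-4-methyl-6-[(1S)-2,6,6-trimethylcyclohex-2-en-1-yl]hex-3-en-1-yl}-2H-chromen-6-ol | CC1=CCCC(C)(C)[C@@H]1CC/C(C)=C/CC[C@@]1(C)C=Cc2cc(O)ccc2O1 | target

**Totals**
Total step count: 21. Longest linear sequence: 12 steps (8, 9, 10, 11, 12, 15, 16, 17, 18, 19, 20, 21). The cyclohexenyl branch (steps 1–7) and the arene branch (steps 13–14) run in parallel.

**Steps most likely to fail, with fallbacks**

Step 3 (Johnson–Claisen). The new C–C bond forms at a ring carbon next to the quaternary CMe2, and at 140 °C with acid the allylic alcohol can dehydrate to a diene. The fallback sets out from 6 and comes back at 11. Acetylation (Ac2O, DMAP, pyridine) gives (1R)-2,4,4-trimethylcyclohex-2-en-1-yl acetate F1. LDA in THF at −78 °C followed by TMSCl gives the silyl ketene acetal 1-[(trimethylsilyl)oxy]vinyl (1R)-2,4,4-trimethylcyclohex-2-en-1-yl ether F2. On warming to 60 °C this undergoes an Ireland–Claisen rearrangement under base, with the same suprafacial chirality transfer, to trimethylsilyl 2-[(1S)-2,6,6-trimethylcyclohex-2-en-1-yl]acetate F3. Aqueous work-up gives 2-[(1S)-2,6,6-trimethylcyclohex-2-en-1-yl]acetic acid F4, and LiAlH4 in THF reduces F4 to 11.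

Step 17 (Pd-catalysed C–O closure on a hindered tertiary Z-allylic alcohol). Protodebromination or Z/E isomerisation may compete, and this exact substrate class is less precedented than saturated ones. The fallback sets out from 32 and comes back at 34. Diimide reduction (TsNHNH2, NaOAc, aq. DME, reflux) saturates the alkyne without touching the aryl bromide and gives (3R)-1-{2-bromo-5-[(triisopropylsilyl)oxy]phenyl}-5-[(tert-butyldimethylsilyl)oxy]-3-methylpentan-3-ol F5. The well-precedented Pd(OAc)2/di-tert-butylphosphinobinaphthyl/Cs2CO3 etherification of this saturated tertiary alcohol gives tert-butyldimethyl{2-[(2R)-2-methyl-6-(triisopropylsilyloxy)-3,4-dihydro-2H-chromen-2-yl]ethoxy}silane F6. Benzylic dehydrogenation with DDQ in refluxing dioxane introduces the C3=C4 double bond and gives 34 (the descriptor changes from R to S by CIP only).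

Step 20 (zinc insertion and sp3–sp2 Negishi coupling). Incomplete insertion, homocoupling or β-hydride elimination could lower the yield with the trisubstituted alkenyl iodide. The fallback sets out from 36 (with 17 unchanged) and comes back at 38. Iodine–lithium exchange with t-BuLi (2.1 equiv, Et2O, −78 °C) gives {2-[(2S)-2-methyl-6-(triisopropylsilyloxy)-2H-chromen-2-yl]ethyl}lithium F7. Trapping with B-methoxy-9-BBN gives the lithium B-alkyl-B-methoxy-9-borabicyclo[3.3.1]nonane ate complex F8. This is coupled with 17 in a B-alkyl Suzuki–Miyaura reaction (PdCl2(dppf), AsPh3, aq. Cs2CO3, DMF, rt) to give 38.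

**Further compounds**
F1 | step 3 | (1R)-2,4,4-trimethylcyclohex-2-en-1-yl acetate | CC(=O)O[C@H]1C(C)=CC(C)(C)CC1
F2 | step 3 | 1-[(trimethylsilyl)oxy]vinyl (1R)-2,4,4-trimethylcyclohex-2-en-1-yl ether | C=C(O[Si](C)(C)C)O[C@H]1C(C)=CC(C)(C)CC1
F3 | step 3 | trimethylsilyl 2-[(1S)-2,6,6-trimethylcyclohex-2-en-1-yl]acetate | CC1=CCCC(C)(C)[C@@H]1CC(=O)O[Si](C)(C)C
F4 | step 3 | 2-[(1S)-2,6,6-trimethylcyclohex-2-en-1-yl]acetic acid | CC1=CCCC(C)(C)[C@@H]1CC(=O)O
F5 | step 17 | (3R)-1-{2-bromo-5-[(triisopropylsilyl)oxy]phenyl}-5-[(tert-butyldimethylsilyl)oxy]-3-methylpentan-3-ol | Brc1ccc(O[Si](C(C)C)(C(C)C)C(C)C)cc1CC[C@@](C)(O)CCO[Si](C)(C)C(C)(C)C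
F6 | step 17 | tert-butyldimethyl{2-[(2R)-2-methyl-6-(triisopropylsilyloxy)-3,4-dihydro-2H-chromen-2-yl]ethoxy}silane | CC(C)(C)[Si](C)(C)OCC[C@@]1(C)CCc2cc(O[Si](C(C)C)(C(C)C)C(C)C)ccc2O1
F7 | step 20 | {2-[(2S)-2-methyl-6-(triisopropylsilyloxy)-2H-chromen-2-yl]ethyl}lithium | [Li]CC[C@@]1(C)C=Cc2cc(O[Si](C(C)C)(C(C)C)C(C)C)ccc2O1
F8 | step 20 | lithium 9-methoxy-9-{2-[(2S)-2-methyl-6-(triisopropylsilyloxy)-2H-chromen-2-yl]ethyl}-9-boranuidabicyclo[3.3.1]nonane | [Li+].CO[B-]1(CC[C@@]2(C)C=Cc3cc(O[Si](C(C)C)(C(C)C)C(C)C)ccc3O2)C2CCCC1CCC2
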